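All runs were computed with made-up constants; the scatter is artificial.

The violet run shows what to watch in the repeat: how fast D is still climbing, not how much of it stands in the flask.

| flask | L | remark | time |
|---|---|---|---|
| violet | 0.050 M | run made earlier |  |
| teal | 0.075 M | run made earlier |  |
| beta | 0.10 M |  | 4.0 h |
| theta | 0.10 M |  | 5.0 h |

| run | time / h | Z / % | X / % | D / % | L / % | J / % |
|---|---|---|---|---|---|---|
| violet | 0.833 | 0.3 | 9.1 | 3.1 | 24.7 | 39.9 |
| violet | 1.50 | 2.2 | 14.6 | 6.3 | 10.9 | 40.2 |
| violet | 2.50 | 5.6 | 17.0 | 20.6 | 4.8 | 30.7 |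
| violet | 3.00 | 7.0 | 15.8 | 26.8 | 4.8 | 27.0 |
| violet | 4.00 | 12.8 | 11.7 | 34.5 | 2.6 | 17.8 |
| violet | 5.00 | 17.2 | 7.9 | 39.9 | 3.6 | 13.9 |
| teal | 0.417 | 0.1 | 2.1 | 1.2 | 48.8 | 28.9 |
| teal | 0.667 | 0 | 5.5 | 1.8 | 33.7 | 36.9 |
| teal | 1.00 | 1.3 | 10.5 | 4.5 | 19.4 | 41.1 |
| teal | 2.00 | 2.8 | 15.2 | 13.6 | 8.4 | 33.8 |
| teal | 3.00 | 7.2 | 14.2 | 24.1 | 4.1 | 24.6 |
| teal | 5.00 | 15.9 | 9.5 | 37.8 | 3.4 | 15.0 |

(scatter of a reading: 1 percentage point)

1. which of these there is most of at the end, counted by the L in it, beta (Z / J / X / D)
2. which of these there is most of at the end, counted by the L in it, theta (Z / J / X / D)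
3. how much there is at the end of the one of these that leads, in percent of the L charged: beta
4. how much there is at the end of the one of these that leads, in percent of the L charged: theta

- reactions considered so far: L -> J; J -> X; X -> D; D <-> Z; L <-> Q
- a reading of L is of its free form alone

We count in hours. From 3.00 h to 4.00 h, violet's D gained 7.7 percentage points, and in the next hour it gained 5.4 points. Their ratio, 0.701, is our hourly slowing factor, the gain of one hour over the gain of the hour before. It splits in two. What reached D and Z together in violet fell from 14 points to 9.8 points, a factor of 0.726. The share of that kept as D went from 57.0% to 55.1%, a factor of 0.966, so in violet the factor of the inflow reads lower than the factor of the share. Each gain carries the scatter of two readings of 1 point, so these factors are readings, not constants.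

Now the accumulated slowing. Summed over later hours at that factor, violet's gains after the reading at 4.00 h come to 18 points, so by this estimate violet's D at that time is still well short of the end of its climb. We therefore expect theta, read at 5.0 h, to stand about 5.4 points above beta, read at 4.0 h.

The forecast puts D first in beta at 32% and D first in theta at 37%, on the ground that “the chain is essentially first-order”. Its gap of 5 points lies close to our hourly gain.

    L → J (k = 1.10 h⁻¹)
    J → X (k = 0.480 h⁻¹)
    X → D (k = 1.00 h⁻¹)
    D ⇌ Z (K = 0.830, k = 0.300 h⁻¹)
    L ⇌ Q (K = 2.40, k = 0.600 h⁻¹)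

D leads in both flasks, with 33.3% in beta and 38.6% in theta, so the hour between gave 5.3 points, close to violet's 5.4 points. The largest single effect on that gap is the backward run from Z to D: with it taken away, the gap is 1.7 points. Adding our 18 points to beta gives 51.3%, and beta left until 40.0 h holds 54.6% of D.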